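## The problem

Target 14 is a 2-aryl-4H-chromen-4-one: benzenoid ring A is fused to pyranone ring C across C4a–C8a, and ring B sits on C2. It has no stereocentre, so the only stereochemical element is a transient alkene geometry in open-chain precursors. The real task is four oxygens in four different states: a methyl ether at C3, free hydroxyls at C5 and C7, and a prenyl ether at C4'. The C3 methyl ether can neither be made by late methylation nor survive a global demethylation, so it has to arrive with the carbon skeleton. The C7 hydroxyl, para to the C4 carbonyl, is the most acidic and the first to meet an electrophile. The C5 hydroxyl is held in a hydrogen bond to C4=O, and the C4' oxygen, the one to be alkylated, lies in between. The prenyl aryl ether is the fragile group: acids ionise it (cleavage, migration to carbon, chroman formation) and hydrogen over palladium saturates or cleaves it, so it cannot be present during an electrophilic ring closure or a benzyl hydrogenolysis. The feature that opens the key step is C4a: it is ortho to O1 and ortho or para to the oxygens at C5 and C7, and a 3,5-dioxygenated phenoxy ring offers two such carbons, equivalent by symmetry, to an acyl carbon (C4) tethered through O1–C2=C3.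

## Retrosynthesis

**O4'–prenyl bond, then O7–Si.** Target 14 is traced to the 7-O-triisopropylsilyl ether 13, and 13 to phenol 11 and prenol 12 by cutting the O–CH2 bond of the prenyl ether. This cut comes last because the prenyl ether cannot pass through the acylation or the hydrogenolysis that precede it. Alkylating the free triphenol 10 directly would send the electrophile to O7, so O7 is masked as a silyl ether in 11; O5 needs no mask because it is chelated. The forward etherification must be neutral enough to spare an aryl silyl ether and must give the linear prenyl isomer, which points to a Mitsunobu reaction.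

**O7–Si and three O–benzyl bonds.** Compound 11 comes from isokaempferide 10 by silylation at the most acidic hydroxyl, and 10 from tribenzyl ether 9 by cleaving all three O–CH2Ph bonds at once. Benzyl is chosen over its neighbours because methyl ethers could not be removed without endangering the C3 methyl ether, and acetal or silyl groups would not survive the Lewis acid of the ring closure. The forward hydrogenolysis must stop short of the tetrasubstituted C2=C3 bond.

**C4–C4a, the key cut.** Flavone 9 is opened between C4 and C4a to acid chloride 8 and hence to the β-aryloxy-α-methoxyacrylic acid 7. The neighbouring cuts are O1–C2 (cyclodehydration of a 1,3-diketone) and O1–C8a (closure onto an ortho-halo aryl ketone). Both need a ring A that already carries a carbon substituent and is therefore desymmetrised. Cutting C4–C4a lets ring A enter as a symmetric phenol, and symmetry decides the regiochemistry. Acid 7 is acyclic and contains every skeletal atom of 9. The forward step asks an acyl cation to reach the ortho carbon of the aryloxy ring, which requires the carbonyl group cis to the aryloxy oxygen.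

**O1–C2.** Acid 7 comes from methyl ester 6 by hydrolysis, and 6 is cut at the aryl vinyl ether bond into phenol 5 and enol triflate 4. This is the most convergent cut available, since it divides the molecule into ring A and the ring B–C3 unit. The forward reaction is an addition–elimination at a fully substituted β-carbon.

**C2–C3.** Triflate 4 comes from β-keto ester 3, and 3 is cut between the ketone carbon (future C2) and the α-carbon (future C3) into methyl methoxyacetate 1 and acid chloride 2. The C3 methoxy group is thereby carried from a commercial two-carbon ester, and no late differentiation of that oxygen is needed.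

## Roads not taken

**Alternative 1:** Ring A is cut at C4a–C8a and built from a linear polyketide. The triketo ester A1 is closed by a magnesium alkoxide Claisen condensation (C6 carbanion onto the C1 ester) to the acylphloroglucinol A2. A second, oxidative closure of O1–C2 would then give 14.
- Merits: no protecting group on ring A, and the prenyl ether is in place before any acid or hydrogen is used.
- Weak points: A1 is a poly-β-carbonyl chain that must be assembled by polyanion chemistry. The Claisen mode competes with aldol closure and with lactonisation to a pyranone. After A2 the pyranone ring still has to be formed oxidatively from an α-methoxychalcone, under conditions the prenyl ether and two free phenols must tolerate.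
- Comparison: this road is better in protecting-group economy. The chosen plan sets against it steps that each have a close analogue, and a ring closure that needs no oxidant.

**Alternative 2:** Ring C is cut at C2=C3. The keto phosphorane A3 is heated, and the ylide carbon attacks the neighbouring aroyl ester carbonyl in an intramolecular Wittig reaction. Loss of the phosphine oxide gives the bis(methoxymethyl) ether A4, and acid then frees O5 and O7.
- Merits: the prenyl ether is introduced on ring B at the outset, so the O7/O4' problem never arises. The key step is neutral, and only one step follows it.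
- Weak points: the ylide is fully substituted and carries a donor, so olefination of an ester carbonyl should be sluggish. Its preparation needs acylation of a methoxymethylene phosphorane. Ring A must be desymmetrised (one free ortho hydroxyl, two acetals). The final acetal cleavage, especially at O7, is an acid step carried out on the acid-labile prenyl ether.
- Comparison: this road has the shorter endgame, one step against four after the key step. The chosen plan sets against it a final fluoride deprotection in place of acid, a symmetric commercial ring A, and acylation of a triply activated carbon in place of a hindered ester olefination.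

**Alternative 3:** Ring A is cut at C5–C6, C7–C8 and C4a–C5 and grown on a pyranone derived from kojic acid A5. Wolff rearrangement of the diazoketone A6 gives a vinylketene, which adds (triisopropylsilyloxy)acetylene A7. Ring opening and 6π electrocyclisation then give A8.
- Merits: A8 is the same compound as 13 of the chosen route. O5 (from the ketene carbon) and O7 (from the alkyne) are differentiated by the mechanism, with the prenyl ether already present, so only desilylation would remain.
- Weak points: A6 requires arylation, oxidation and diazo transfer on the kojic acid core. The "vinyl" unit of the ketene is the electron-poor C=C of a 4-pyranone, a substrate type for which the benzannulation lacks close analogy. The pyranone and the prenyl alkene are both exposed to the ketene and to the light or heat of the Wolff step. A7 is a sensitive reagent.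
- Comparison: if it worked, this would be the most direct entry to 13, and on that point it is better. The chosen plan reaches 13 three steps after its key step, but every step has a close analogue.

Key step: step 5

## Route

Assumptions:
- Compounds 4, 6, 7 and 8 are drawn as E isomers (carbonyl group cis to the oxygen on the future C2). This is the geometry expected from chelation-controlled triflation and retentive substitution. Any Z component would converge on 9, because step 5 equilibrates the geometry.
- Compounds 2 and 5 are taken as purchased.

Step 1
Reactants: 1 methyl 2-methoxyacetate; 2 4-(benzyloxy)benzoyl chloride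
Product: 3 methyl 3-[4-(benzyloxy)phenyl]-2-methoxy-3-oxopropanoate (racemic)
Conditions: 1 (2.1 equiv), LiN(i-Pr)2 (2.1 equiv), THF, −78 °C; then 2 (1.0 equiv), −78 → −40 °C; aq. NH4Cl
Reagents that add atoms: none
Why: Claisen-type C-acylation of an ester lithium enolate by an acid chloride; the second equivalent of enolate deprotonates the more acidic β-keto ester as it forms and so prevents double acylation. The stereocentre at C2 is formed racemic and is erased in step 2.

Step 2
Reactants: 3 methyl 3-[4-(benzyloxy)phenyl]-2-methoxy-3-oxopropanoate
Product: 4 methyl (2E)-3-[4-(benzyloxy)phenyl]-2-methoxy-3-[(trifluoromethanesulfonyl)oxy]prop-2-enoate (triflyloxy group cis to the ester)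
Conditions: Tf2O (1.2 equiv), i-Pr2NEt (1.5 equiv), LiOTf (1.5 equiv), CH2Cl2, −78 → 0 °C
Reagents that add atoms: trifluoromethanesulfonic anhydride, O=S(=O)(OS(=O)(=O)C(F)(F)F)C(F)(F)F
Why: Enol triflate formation by O-sulfonylation of a β-keto ester enolate; soft enolisation in the presence of lithium should give the chelated enolate, which places the triflyloxy group cis to the ester.

Step 3
Reactants: 4 methyl (2E)-3-[4-(benzyloxy)phenyl]-2-methoxy-3-[(trifluoromethanesulfonyl)oxy]prop-2-enoate; 5 3,5-bis(benzyloxy)phenol
Product: 6 methyl (2E)-3-[3,5-bis(benzyloxy)phenoxy]-3-[4-(benzyloxy)phenyl]-2-methoxyprop-2-enoate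
Conditions: 5 (1.1 equiv), Cs2CO3 (1.5 equiv), MeCN, 25 → 50 °C
Reagents that add atoms: none
Why: Nucleophilic vinylic substitution by addition–elimination: the caesium phenoxide adds to the triflate-bearing carbon and the resulting ester enolate expels triflate, as in the usual preparation of β-aryloxyacrylates from β-sulfonyloxy or β-halo acrylates. Retention of geometry is expected but is not essential.

Step 4
Reactants: 6 methyl (2E)-3-[3,5-bis(benzyloxy)phenoxy]-3-[4-(benzyloxy)phenyl]-2-methoxyprop-2-enoate
Product: 7 (2E)-3-[3,5-bis(benzyloxy)phenoxy]-3-[4-(benzyloxy)phenyl]-2-methoxyprop-2-enoic acid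
Conditions: LiOH·H2O (5 equiv), THF/MeOH/H2O, 50 °C; then 1 M HCl to pH 3, 0 °C
Reagents that add atoms: lithium hydroxide, [Li+].[OH-]
Why: Ester saponification by acyl–oxygen cleavage, as in the classical hydrolysis of β-aryloxycinnamates. The β-carbon is fully substituted and flanked by two oxygen donors, so hydroxide should attack the ester carbonyl and not displace the aryloxide.

Step 5
Reactants: 7 (2E)-3-[3,5-bis(benzyloxy)phenoxy]-3-[4-(benzyloxy)phenyl]-2-methoxyprop-2-enoic acid
Product: 9 5,7-bis(benzyloxy)-2-[4-(benzyloxy)phenyl]-3-methoxy-4H-chromen-4-one, via acid chloride 8 (not isolated)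
Conditions: (COCl)2 (1.2 equiv), cat. DMF, CH2Cl2, 0 °C; volatiles stripped; SnCl4 (1.1 equiv), CH2Cl2, −78 → −20 °C; cold aq. NaHCO3
Reagents that add atoms: oxalyl chloride, O=C(Cl)C(Cl)=O (supplies the chlorine of 8; none of its atoms remains in 9)
Why: Oxalyl chloride with catalytic DMF converts 7 into acid chloride 8, and SnCl4 ionises 8 to an acyl cation that is stabilised as a ketene–oxocarbenium ion by the aryloxy oxygen on the future C2. The cation attacks an ortho carbon of the 3,5-bis(benzyloxy)phenoxy ring and loss of a proton forms C4–C4a; this is an intramolecular Friedel–Crafts acylation, the closing event of the Simonis-type chromone synthesis from β-aryloxyacrylic acids and of xanthone synthesis from 2-aryloxybenzoic acids. Ring C closes in a six-membered mode, exo with respect to the acyl C=O (6-exo-trig at the acyl carbon), and no stereocentre is formed. Regiochemistry needs no control: the two ortho carbons are equivalent by symmetry, each is ortho to O1, ortho to one benzyloxy group and para to the other, and the carbon between the two benzyloxy groups cannot be reached by the tether. The ortho carbons of ring B are meta to their benzyloxy group and would require a five-membered closure, so they do not compete. The required geometry (acyl group cis to the aryloxy group) is present in 8 as drawn, and a Z isomer can reach it by rotation about C2–C3 in the cation, where that bond has single-bond character. The benzyl ethers should survive brief contact with SnCl4 at low temperature; the 5-benzyloxy group, which becomes chelated to tin in the product, is the most exposed, hence the cold quench.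

Step 6
Reactants: 9 5,7-bis(benzyloxy)-2-[4-(benzyloxy)phenyl]-3-methoxy-4H-chromen-4-one
Product: 10 5,7-dihydroxy-2-(4-hydroxyphenyl)-3-methoxy-4H-chromen-4-one (isokaempferide)
Conditions: H2 (1 atm), 10% Pd/C, THF/MeOH, 25 °C
Reagents that add atoms: none
Why: Hydrogenolysis of three benzyl aryl ethers; the tetrasubstituted, doubly heteroatom-substituted C2=C3 bond of the pyranone is not expected to be reduced at atmospheric pressure.

Step 7
Reactants: 10 5,7-dihydroxy-2-(4-hydroxyphenyl)-3-methoxy-4H-chromen-4-one
Product: 11 5-hydroxy-2-(4-hydroxyphenyl)-3-methoxy-7-[(triisopropylsilyl)oxy]-4H-chromen-4-one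
Conditions: i-Pr3SiCl (1.05 equiv), imidazole (2.2 equiv), DMF, 0 °C
Reagents that add atoms: chlorotriisopropylsilane, CC(C)[Si](Cl)(C(C)C)C(C)C
Why: Site-selective O-silylation of a phenol: the C7 hydroxyl, para to the C4 carbonyl, is the most acidic and is the one present as phenoxide in the imidazole buffer, the same preference that directs monoalkylation of such flavones to O7. The C5 hydroxyl is held by its hydrogen bond to C4=O, and the bulk of the silyl group disfavours a second silylation.

Step 8
Reactants: 11 5-hydroxy-2-(4-hydroxyphenyl)-3-methoxy-7-[(triisopropylsilyl)oxy]-4H-chromen-4-one; 12 3-methylbut-2-en-1-ol (prenol)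
Product: 13 5-hydroxy-3-methoxy-2-{4-[(3-methylbut-2-en-1-yl)oxy]phenyl}-7-[(triisopropylsilyl)oxy]-4H-chromen-4-one
Conditions: 12 (1.3 equiv), PPh3 (1.4 equiv), DIAD (1.4 equiv), THF, 0 → 25 °C
Reagents that add atoms: none
Why: Mitsunobu etherification: the C4' hydroxyl is the only unhindered acidic phenol left and displaces the oxyphosphonium group of activated prenol at the primary carbon (SN2), giving the linear prenyl ether. The chelated C5 hydroxyl does not react under these conditions, and the neutral medium spares the silyl ether.

Step 9
Reactants: 13 5-hydroxy-3-methoxy-2-{4-[(3-methylbut-2-en-1-yl)oxy]phenyl}-7-[(triisopropylsilyl)oxy]-4H-chromen-4-one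
Product: 14 5,7-dihydroxy-3-methoxy-2-{4-[(3-methylbut-2-en-1-yl)oxy]phenyl}-4H-chromen-4-one
Conditions: Bu4NF (1.1 equiv), AcOH (1.1 equiv), THF, 0 °C
Reagents that add atoms: none
Why: Fluoride-induced cleavage of an aryl silyl ether, fast here because the C7 phenoxide is a good leaving group. The prenyl ether, the methyl ether and the chromone are inert to buffered fluoride.

## Compound list

1 | methyl 2-methoxyacetate | COCC(=O)OC | starting material
2 | 4-(benzyloxy)benzoyl chloride | O=C(Cl)c1ccc(OCc2ccccc2)cc1 | starting material
3 | methyl 3-[4-(benzyloxy)phenyl]-2-methoxy-3-oxopropanoate (racemic) | COC(=O)C(OC)C(=O)c1ccc(OCc2ccccc2)cc1 | intermediate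
4 | methyl (2E)-3-[4-(benzyloxy)phenyl]-2-methoxy-3-[(trifluoromethanesulfonyl)oxy]prop-2-enoate | COC(=O)/C(OC)=C(\OS(=O)(=O)C(F)(F)F)c1ccc(OCc2ccccc2)cc1 | intermediate
5 | 3,5-bis(benzyloxy)phenol | Oc1cc(OCc2ccccc2)cc(OCc2ccccc2)c1 | starting material
6 | methyl (2E)-3-[3,5-bis(benzyloxy)phenoxy]-3-[4-(benzyloxy)phenyl]-2-methoxyprop-2-enoate | COC(=O)/C(OC)=C(\Oc1cc(OCc2ccccc2)cc(OCc2ccccc2)c1)c1ccc(OCc2ccccc2)cc1 | intermediate
7 | (2E)-3-[3,5-bis(benzyloxy)phenoxy]-3-[4-(benzyloxy)phenyl]-2-methoxyprop-2-enoic acid | OC(=O)/C(OC)=C(\Oc1cc(OCc2ccccc2)cc(OCc2ccccc2)c1)c1ccc(OCc2ccccc2)cc1 | intermediate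
8 | (2E)-3-[3,5-bis(benzyloxy)phenoxy]-3-[4-(benzyloxy)phenyl]-2-methoxyprop-2-enoyl chloride | ClC(=O)/C(OC)=C(\Oc1cc(OCc2ccccc2)cc(OCc2ccccc2)c1)c1ccc(OCc2ccccc2)cc1 | intermediate (not isolated)
9 | 5,7-bis(benzyloxy)-2-[4-(benzyloxy)phenyl]-3-methoxy-4H-chromen-4-one | COc1c(-c2ccc(OCc3ccccc3)cc2)oc2cc(OCc3ccccc3)cc(OCc3ccccc3)c2c1=O | intermediate
10 | 5,7-dihydroxy-2-(4-hydroxyphenyl)-3-methoxy-4H-chromen-4-one (isokaempferide) | COc1c(-c2ccc(O)cc2)oc2cc(O)cc(O)c2c1=O | intermediate
11 | 5-hydroxy-2-(4-hydroxyphenyl)-3-methoxy-7-[(triisopropylsilyl)oxy]-4H-chromen-4-one | COc1c(-c2ccc(O)cc2)oc2cc(O[Si](C(C)C)(C(C)C)C(C)C)cc(O)c2c1=O | intermediate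
12 | 3-methylbut-2-en-1-ol (prenol) | CC(C)=CCO | starting material
13 | 5-hydroxy-3-methoxy-2-{4-[(3-methylbut-2-en-1-yl)oxy]phenyl}-7-[(triisopropylsilyl)oxy]-4H-chromen-4-one | COc1c(-c2ccc(OCC=C(C)C)cc2)oc2cc(O[Si](C(C)C)(C(C)C)C(C)C)cc(O)c2c1=O | intermediate
14 | 5,7-dihydroxy-3-methoxy-2-{4-[(3-methylbut-2-en-1-yl)oxy]phenyl}-4H-chromen-4-one | COc1c(-c2ccc(OCC=C(C)C)cc2)oc2cc(O)cc(O)c2c1=O | target

## Step count and weak points

Total step count: 9. Longest linear sequence: 9 steps (1 and 2 to 14); 5 enters at step 3 and 12 at step 8.

**Step 5 (key step).** The most likely failures are chelation-assisted loss of the benzyl group on O5 once the chromone carbonyl binds tin, and cleavage of the aryl vinyl ether before ring closure. The second arises because the cation carries positive charge on C2, where chloride or traces of water can add and expel phenol 5. Partial loss of the O5 benzyl group would not harm the route, since step 6 removes all benzyl groups; fragmentation would.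
Fallback: it sets out from 3 and returns at 10. Keto ester 3 is heated with phloroglucinol at about 240 °C, neat or in diphenyl ether, while methanol distils off. Acyl transfer to the free phenol, C-acylation and cyclodehydration (the Mentzer pyrone synthesis) should give 2-[4-(benzyloxy)phenyl]-5,7-dihydroxy-3-methoxy-4H-chromen-4-one F1. Hydrogenolysis of its single benzyl ether (H2, Pd/C) gives 10. Ring C is then built without Lewis acid and without ethers on ring A.

**Step 3.** Conjugate addition may be slow, because the acceptor carbon is fully substituted and the alkene carries a methoxy donor. The phenoxide may then attack sulfur instead, transferring the triflyl group and returning the enolate of 3.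
Fallback: it sets out from 4 and 5 and returns at 6. The same bond is made by C–O cross-coupling under zerovalent palladium catalysis (Pd2(dba)3, 2-(di-tert-butylphosphino)-2',4',6'-triisopropylbiphenyl, K3PO4, toluene, 80 °C), a known coupling of alkenyl triflates with phenols. Oxidative addition into C–OTf and reductive elimination from an electron-poor alkenyl palladium do not depend on the electrophilicity of the alkene, and the weak heterogeneous base keeps the concentration of free phenoxide low. The path makes no compound outside the list (F0).

**Step 7.** Discrimination between O7 and O4' may be insufficient, with silylation at both sites or at the wrong one, because the two acidities are not far apart.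
Fallback: it sets out from 10 and returns at 14, with no protecting group. Compound 10 is converted into its 7,4'-dianion (KOt-Bu, 2.1 equiv, DMF, 0 °C) and treated with one equivalent of prenyl bromide. In the dianion the less stabilised, more basic C4' phenoxide is the better nucleophile, a regiochemical reversal known for 7,4'-dihydroxyisoflavones, so O-alkylation should occur at C4'. The path makes no compound outside the list (F0).

**Step 8.** Two processes threaten it: allylic transposition (SN2' attack, giving the 1,1-dimethylallyl ether), and silyl loss from the acidic O7 under the basic betaine, which would open O7 to alkylation.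
Fallback: it sets out from 10 and returns at 14, changing both the mask and the alkylation mode.
- Acylation of 10 with pivaloyl chloride (1.0 equiv, i-Pr2NEt, THF, −20 °C) at the most acidic hydroxyl should give 5-hydroxy-2-(4-hydroxyphenyl)-3-methoxy-4-oxo-4H-chromen-7-yl pivalate F2.
- Williamson alkylation with prenyl bromide (K2CO3, acetone, 40 °C) should give 5-hydroxy-3-methoxy-2-{4-[(3-methylbut-2-en-1-yl)oxy]phenyl}-4-oxo-4H-chromen-7-yl pivalate F3.
- Methanolysis of the activated aryl ester (K2CO3, MeOH, 0 °C) gives 14.

## Further compounds

F1 | step 5 | 2-[4-(benzyloxy)phenyl]-5,7-dihydroxy-3-methoxy-4H-chromen-4-one | COc1c(-c2ccc(OCc3ccccc3)cc2)oc2cc(O)cc(O)c2c1=O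
F0 | step 3 | none | none
F0 | step 7 | none | none
F2 | step 8 | 5-hydroxy-2-(4-hydroxyphenyl)-3-methoxy-4-oxo-4H-chromen-7-yl pivalate | COc1c(-c2ccc(O)cc2)oc2cc(OC(=O)C(C)(C)C)cc(O)c2c1=O
F3 | step 8 | 5-hydroxy-3-methoxy-2-{4-[(3-methylbut-2-en-1-yl)oxy]phenyl}-4-oxo-4H-chromen-7-yl pivalate | COc1c(-c2ccc(OCC=C(C)C)cc2)oc2cc(OC(=O)C(C)(C)C)cc(O)c2c1=O
A1 | alternative 1 | methyl (8Z)-8-methoxy-9-{4-[(3-methylbut-2-en-1-yl)oxy]phenyl}-3,5,7-trioxonon-8-enoate | COC(=O)CC(=O)CC(=O)CC(=O)/C(OC)=C/c1ccc(OCC=C(C)C)cc1
A2 | alternative 1 | (2Z)-2-methoxy-3-{4-[(3-methylbut-2-en-1-yl)oxy]phenyl}-1-(2,4,6-trihydroxyphenyl)prop-2-en-1-one | O=C(/C(OC)=C/c1ccc(OCC=C(C)C)cc1)c1c(O)cc(O)cc1O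
A3 | alternative 2 | 3,5-bis(methoxymethoxy)-2-[2-methoxy-2-(triphenyl-λ5-phosphanylidene)acetyl]phenyl 4-[(3-methylbut-2-en-1-yl)oxy]benzoate | COCOc1cc(OCOC)c(C(=O)C(OC)=P(c2ccccc2)(c2ccccc2)c2ccccc2)c(OC(=O)c2ccc(OCC=C(C)C)cc2)c1
A4 | alternative 2 | 3-methoxy-5,7-bis(methoxymethoxy)-2-{4-[(3-methylbut-2-en-1-yl)oxy]phenyl}-4H-chromen-4-one | COCOc1cc(OCOC)c2c(c1)oc(-c1ccc(OCC=C(C)C)cc1)c(OC)c2=O
A5 | alternative 3 | 5-hydroxy-2-(hydroxymethyl)-4H-pyran-4-one (kojic acid) | O=c1cc(CO)occ1O
A6 | alternative 3 | 2-(2-diazoacetyl)-5-methoxy-6-{4-[(3-methylbut-2-en-1-yl)oxy]phenyl}-4H-pyran-4-one | COc1c(-c2ccc(OCC=C(C)C)cc2)oc(C(=O)C=[N+]=[N-])cc1=O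
A7 | alternative 3 | (ethynyloxy)triisopropylsilane | C#CO[Si](C(C)C)(C(C)C)C(C)C
A8 | alternative 3 | 5-hydroxy-3-methoxy-2-{4-[(3-methylbut-2-en-1-yl)oxy]phenyl}-7-[(triisopropylsilyl)oxy]-4H-chromen-4-one | COc1c(-c2ccc(OCC=C(C)C)cc2)oc2cc(O[Si](C(C)C)(C(C)C)C(C)C)cc(O)c2c1=O
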